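**Convention and assumption:** the target is taken exactly as drawn, i.e. the (1R,7S,8R,10S)-guaiane (the propanoate analogue of torilin). Guaiane locants are used in the text (C3 ketone, C4=C5, C7 side-chain carbon, C8 oxygenated carbon, C10 methyl carbon, C11 carbinol carbon), and β is the face of the C10 methyl group.

**Retrosynthetic overview**
1. Target ⇒ torilolone (8β,11-diol) by two chemoselective acylations: secondary OH as propanoate, then tertiary OH as acetate.
2. Key C8–O bond: carbamate-directed γ-C–H oxygenation of a monocyclic tertiary carbinol; the oxygen is delivered from the C11 oxygen tether, cis to the side chain, as a cyclic carbonate.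
3. Five-membered ring formed last: aldol condensation of a 2-(2-oxobutyl)cycloheptanone; the same pot removes the carbonate.
4. C10 and C1: CuH asymmetric conjugate reduction of a 3-methylcycloheptenone and trans-propargylation of the enolate; C11–O by Mukaiyama hydration.
5. Seven-membered ring formed first: one-carbon Saegusa–Ito ring expansion of (R)-carvone, which supplies C7.

**Route**

Step 1
Reactants: 1 (R)-(−)-carvone
Product: 2 trimethyl{[(5R)-2-methyl-5-(prop-1-en-2-yl)cyclohex-1-en-1-yl]oxy}silane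
Conditions: LiBH(s-Bu)3 (1.1 equiv), THF, −78 °C; then Me3SiCl, −78 → 0 °C
Reagents that add atoms: chlorotrimethylsilane, C[Si](C)(C)Cl
Why: Conjugate reduction of the β-unsubstituted enone by the hindered borohydride gives the regiodefined lithium enolate, which is O-silylated to the tetrasubstituted silyl enol ether; the carvone stereocentre (future C7) is untouched.

Step 2
Reactants: 2 trimethyl{[(5R)-2-methyl-5-(prop-1-en-2-yl)cyclohex-1-en-1-yl]oxy}silane
Product: 3 (1S,3R,6S)-6-methyl-3-(prop-1-en-2-yl)-1-(trimethylsilyloxy)bicyclo[4.1.0]heptane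
Conditions: Et2Zn (1.5 equiv), CH2I2 (1.6 equiv), CH2Cl2, 0 °C → rt
Reagents that add atoms: diiodomethane, ICI
Why: Simmons–Smith (Furukawa) cyclopropanation, in which the zinc carbenoid reacts faster with the electron-rich silyl enol ether than with the 1,1-disubstituted isopropenyl alkene; the two new centres are cis by necessity and are erased in step 3 (the other face isomer converges).

Step 3
Reactants: 3 (1S,3R,6S)-6-methyl-3-(prop-1-en-2-yl)-1-(trimethylsilyloxy)bicyclo[4.1.0]heptane
Product: 5 (6R)-3-methyl-6-(prop-1-en-2-yl)cyclohept-2-en-1-one, via β-chloro ketone 4 (not isolated)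
Conditions: FeCl3 (2.5 equiv), DMF, 0 °C → rt; then NaOAc, MeOH, reflux
Reagents that add atoms: none
Why: Saegusa–Ito ring expansion, in which one-electron oxidation of the siloxycyclopropane cleaves the internal bond, chlorine transfer gives the β-chloro cycloheptanone and acetate-induced elimination gives the conjugated enone.

Step 4
Reactants: 5 (6R)-3-methyl-6-(prop-1-en-2-yl)cyclohept-2-en-1-one; 6 1-bromobut-2-yne
Product: 8 (2R,3S,6R)-2-(but-2-yn-1-yl)-3-methyl-6-(prop-1-en-2-yl)cycloheptan-1-one, via bis(enoxy)silane 7 (not isolated)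
Conditions: CuCl (5 mol %), NaOtBu (5 mol %), (S)-p-tol-BINAP (5 mol %), Ph2SiH2 (0.55 equiv), toluene, −20 °C; then Bu4N[Ph3SiF2] (1.2 equiv), 6 (1.5 equiv), CH2Cl2, rt
Reagents that add atoms: none
Why: Copper hydride asymmetric conjugate reduction (Buchwald type) sets C10 under catalyst control with hydride delivered to the α face (the mirror-image ligand is taken if the facial sense proves opposite), and fluoride-triggered alkylation of the regiodefined silyl enolate with the propargylic bromide occurs anti to the new methyl group, setting C1 trans.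

Step 5
Reactants: 8 (2R,3S,6R)-2-(but-2-yn-1-yl)-3-methyl-6-(prop-1-en-2-yl)cycloheptan-1-one
Product: 9 (2R,3S,6R)-3-methyl-2-(2-oxobutyl)-6-(prop-1-en-2-yl)cycloheptan-1-one
Conditions: Ph3PAuNTf2 (2 mol %), 1,4-dioxane–H2O (10:1), 60 °C
Reagents that add atoms: water, O
Why: Gold-catalysed alkyne hydration with 5-exo participation of the ring carbonyl places the new carbonyl on the proximal alkyne carbon and gives the 1,4-diketone, while the isopropenyl alkene is inert.

Step 6
Reactants: 9 (2R,3S,6R)-3-methyl-2-(2-oxobutyl)-6-(prop-1-en-2-yl)cycloheptan-1-one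
Product: 10 (2R,3S,6R)-6-(2-hydroxypropan-2-yl)-3-methyl-2-(2-oxobutyl)cycloheptan-1-one
Conditions: Co(acac)2 (20 mol %), PhSiH3 (2 equiv), O2 (1 atm), THF, 0 °C → rt
Reagents that add atoms: dioxygen, O=O
Why: Mukaiyama hydration (cobalt hydride hydrogen atom transfer, then O2 capture) converts the 1,1-disubstituted alkene into the Markovnikov tertiary alcohol without touching the ketones; no stereocentre is formed.

Step 7
Reactants: 10 (2R,3S,6R)-6-(2-hydroxypropan-2-yl)-3-methyl-2-(2-oxobutyl)cycloheptan-1-one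
Product: 11 2-[(1R,4R,5S)-5-methyl-3-oxo-4-(2-oxobutyl)cycloheptyl]propan-2-yl (2,2,2-trifluoroethyl)carbamate
Conditions: CF3CH2NCO (1.5 equiv), CuCl (10 mol %), DMF, rt
Reagents that add atoms: 2,2,2-trifluoroethyl isocyanate, O=C=NCC(F)(F)F
Why: CuCl-catalysed addition of a hindered tertiary alcohol to an isocyanate gives the N–H carbamate that serves as the radical relay group.

Step 8
Reactants: 11 2-[(1R,4R,5S)-5-methyl-3-oxo-4-(2-oxobutyl)cycloheptyl]propan-2-yl (2,2,2-trifluoroethyl)carbamate
Product: 15 cis-fused cyclic carbonate of the 8β,11-diol diketone, via N-iodocarbamate 12 (not isolated), via 8α-iodide 13 (not isolated), via cyclic iminocarbonate 14 (not isolated)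
Conditions: PhI(OAc)2 (2.2 equiv), I2 (0.3 equiv), 1,2-dichloroethane, blue LEDs, rt; then AcOH–H2O, 40 °C
Reagents that add atoms: water, O
Why: Proposed new method: a one-flask visible-light iodine relay on the N–H carbamate, in which N-iodination and N–I homolysis give an amidyl radical that abstracts hydrogen by 1,6-transfer through a seven-membered transition state from C8 (the other γ-methylene, C6, is α to the ketone and polarity-mismatched), iodine-atom transfer anti to the bulky side chain gives the 8α-iodide, and oxidation of C–I to a trivalent alkyl iodane triggers intramolecular SN2 attack of the carbamate carbonyl oxygen from the β face with inversion, the unreactive 8β-iodide being recycled by iodine exchange so that O-8 ends cis to the C7 side chain (8R) before the imine is hydrolysed to the carbonate; the closest known reactions are the stoichiometric N-bromocarbamate route to 1,3-diols (Hofmann–Löffler–Freytag type) and iodine-catalysed C–H amination of sulfonamides, neither shown as a catalytic-iodine oxygenation of an unactivated ring methylene.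

Step 9
Reactants: 15 cis-fused cyclic carbonate of the 8β,11-diol diketone
Product: 18 torilolone [(5S,6R,8S,8aR)-6-hydroxy-5-(2-hydroxypropan-2-yl)-3,8-dimethyl-4,5,6,7,8,8a-hexahydroazulen-2(1H)-one], via diol diketone 16 (not isolated), via aldol adduct 17 (not isolated)
Conditions: KOH (5 equiv), MeOH–H2O (4:1), 60 °C
Reagents that add atoms: none
Why: Hydroxide cleaves the six-membered carbonate and drives the intramolecular aldol condensation of the 1,4-diketone (ethyl-ketone enolate onto the ring carbonyl, then E1cB dehydration) to the tetrasubstituted cyclopentenone, the alternative aldol mode being reversible because it would need a bridgehead alkene, and C1 stays trans to the C10 methyl group.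

Step 10
Reactants: 18 torilolone
Product: 19 [(5S,6R,8S,8aR)-5-(2-hydroxypropan-2-yl)-3,8-dimethyl-2-oxo-1,2,4,5,6,7,8,8a-octahydroazulen-6-yl] propanoate
Conditions: (EtCO)2O (1.2 equiv), Et3N, DMAP (5 mol %), CH2Cl2, 0 °C
Reagents that add atoms: propanoic anhydride, CCC(=O)OC(=O)CC
Why: DMAP-catalysed acylation discriminates the secondary C8 hydroxyl from the tertiary C11 hydroxyl.

Step 11
Reactants: 19 [(5S,6R,8S,8aR)-5-(2-hydroxypropan-2-yl)-3,8-dimethyl-2-oxo-1,2,4,5,6,7,8,8a-octahydroazulen-6-yl] propanoate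
Product: 20 [(5S,6R,8S,8aR)-5-(2-acetoxypropan-2-yl)-3,8-dimethyl-2-oxo-1,2,4,5,6,7,8,8a-octahydroazulen-6-yl] propanoate
Conditions: Ac2O (5 equiv), DMAP (1 equiv), Et3N, CH2Cl2, 40 °C
Reagents that add atoms: acetic anhydride, CC(=O)OC(C)=O
Why: Steglich-type DMAP acylation with excess anhydride acetylates the remaining tertiary alcohol under basic, non-ionising conditions that avoid acyl scrambling and E1 dehydration.

**Compound list**

1 | (R)-(−)-carvone, (5R)-2-methyl-5-(prop-1-en-2-yl)cyclohex-2-en-1-one | CC1=CC[C@H](CC1=O)C(C)=C | starting material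
2 | trimethyl{[(5R)-2-methyl-5-(prop-1-en-2-yl)cyclohex-1-en-1-yl]oxy}silane | CC1=C(O[Si](C)(C)C)C[C@@H](CC1)C(C)=C | intermediate
3 | (1S,3R,6S)-6-methyl-3-(prop-1-en-2-yl)-1-(trimethylsilyloxy)bicyclo[4.1.0]heptane (cyclopropane anti to the isopropenyl group; the syn isomer converges) | C[C@]12C[C@@]1(O[Si](C)(C)C)C[C@@H](CC2)C(C)=C | intermediate
4 | (6R)-3-chloro-3-methyl-6-(prop-1-en-2-yl)cycloheptan-1-one (both C3 epimers) | C1CC(C)(Cl)CC(=O)C[C@@H]1C(C)=C | intermediate
5 | (6R)-3-methyl-6-(prop-1-en-2-yl)cyclohept-2-en-1-one | C1CC(C)=CC(=O)C[C@@H]1C(C)=C | intermediate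
6 | 1-bromobut-2-yne | CC#CCBr | starting material
7 | bis{[(3S,6R)-3-methyl-6-(prop-1-en-2-yl)cyclohept-1-en-1-yl]oxy}diphenylsilane | C1C[C@H](C)C=C(O[Si](c2ccccc2)(c2ccccc2)OC3=C[C@@H](C)CC[C@H](C3)C(C)=C)C[C@@H]1C(C)=C | intermediate
8 | (2R,3S,6R)-2-(but-2-yn-1-yl)-3-methyl-6-(prop-1-en-2-yl)cycloheptan-1-one | C1C[C@H](C)[C@@H](CC#CC)C(=O)C[C@@H]1C(C)=C | intermediate
9 | (2R,3S,6R)-3-methyl-2-(2-oxobutyl)-6-(prop-1-en-2-yl)cycloheptan-1-one | C1C[C@H](C)[C@@H](CC(=O)CC)C(=O)C[C@@H]1C(C)=C | intermediate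
10 | (2R,3S,6R)-6-(2-hydroxypropan-2-yl)-3-methyl-2-(2-oxobutyl)cycloheptan-1-one | C1C[C@H](C)[C@@H](CC(=O)CC)C(=O)C[C@@H]1C(C)(C)O | intermediate
11 | 2-[(1R,4R,5S)-5-methyl-3-oxo-4-(2-oxobutyl)cycloheptyl]propan-2-yl (2,2,2-trifluoroethyl)carbamate | C1C[C@H](C)[C@@H](CC(=O)CC)C(=O)C[C@@H]1C(C)(C)OC(=O)NCC(F)(F)F | intermediate
12 | N-iodo derivative of carbamate 11 | C1C[C@H](C)[C@@H](CC(=O)CC)C(=O)C[C@@H]1C(C)(C)OC(=O)N(I)CC(F)(F)F | intermediate
13 | 8α-iodide of carbamate 11 (iodine on the ring carbon next to the side-chain carbon, trans to the side chain) | I[C@H]1C[C@H](C)[C@@H](CC(=O)CC)C(=O)C[C@@H]1C(C)(C)OC(=O)NCC(F)(F)F | intermediate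
14 | cis-fused cyclic N-(2,2,2-trifluoroethyl)iminocarbonate (2-imino-1,3-dioxane spanning O-8β and O-11) | FC(F)(F)CN=C1O[C@@H]2C[C@H](C)[C@@H](CC(=O)CC)C(=O)C[C@@H]2C(C)(C)O1 | intermediate
15 | cis-fused cyclic carbonate (1,3-dioxan-2-one spanning O-8β and O-11) of diol diketone 16 | O=C1O[C@@H]2C[C@H](C)[C@@H](CC(=O)CC)C(=O)C[C@@H]2C(C)(C)O1 | intermediate
16 | (2R,3S,5R,6S)-5-hydroxy-6-(2-hydroxypropan-2-yl)-3-methyl-2-(2-oxobutyl)cycloheptan-1-one | O[C@@H]1C[C@H](C)[C@@H](CC(=O)CC)C(=O)C[C@@H]1C(C)(C)O | intermediate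
17 | aldol adduct, (5S,6R,8S,8aR)-3a,6-dihydroxy-5-(2-hydroxypropan-2-yl)-3,8-dimethyloctahydroazulen-2(1H)-one (C3 and C3a epimers) | O[C@@H]1C[C@H](C)[C@H]2CC(=O)C(C)C2(O)C[C@@H]1C(C)(C)O | intermediate
18 | torilolone, (5S,6R,8S,8aR)-6-hydroxy-5-(2-hydroxypropan-2-yl)-3,8-dimethyl-4,5,6,7,8,8a-hexahydroazulen-2(1H)-one | O[C@@H]1C[C@H](C)[C@H]2CC(=O)C(C)=C2C[C@@H]1C(C)(C)O | intermediate
19 | [(5S,6R,8S,8aR)-5-(2-hydroxypropan-2-yl)-3,8-dimethyl-2-oxo-1,2,4,5,6,7,8,8a-octahydroazulen-6-yl] propanoate | CCC(=O)O[C@@H]1C[C@H](C)[C@H]2CC(=O)C(C)=C2C[C@@H]1C(C)(C)O | intermediate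
20 | [(5S,6R,8S,8aR)-5-(2-acetoxypropan-2-yl)-3,8-dimethyl-2-oxo-1,2,4,5,6,7,8,8a-octahydroazulen-6-yl] propanoate | CCC(=O)O[C@@H]1C[C@H](C)[C@H]2CC(=O)C(C)=C2C[C@@H]1C(C)(C)OC(C)=O | target

**Step count**

Total steps: 11. Longest linear sequence: 11 steps (1 → 20).

**Steps most likely to fail, with fallbacks**

Step 8 (the proposed iodine relay). Likely failure modes are α-iodination of the two ketones, β-scission, or a poor 1,6-transfer at an unactivated ring methylene. The fallback uses known hydroxyl-directed C–H silylation and sets out from 10. KOH in aqueous MeOH effects the aldol condensation first and gives (5R,8S,8aR)-5-(2-hydroxypropan-2-yl)-3,8-dimethyl-4,5,6,7,8,8a-hexahydroazulen-2(1H)-one F1. Et2SiHCl and imidazole convert it into the diethylhydrosilyl ether F2. [Ir(cod)OMe]2 with 3,4,7,8-tetramethyl-1,10-phenanthroline and norbornene in THF at 100 °C closes the γ-C–H silylation product, the C8-silylated oxasilolane F3. The trans ring fusion is expected by analogy with equatorial selectivity in known cases, and C8 is preferred over the more congested allylic C6. Tamao–Fleming oxidation (H2O2, KHCO3) gives 8-epi-torilolone F4 with the 8α-hydroxyl. Mitsunobu esterification with propanoic acid (PPh3, DIAD, toluene) inverts C8 and returns to the route at 19.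

Step 4 (one-pot CuH reduction and propargylation). Likely failure modes are sluggish or O-selective alkylation of the seven-ring enolate and a low trans ratio. The fallback sets out from 5 with the same asymmetric reduction, but the crude bis(enoxy)silane 7 is treated with 2-nitrobut-1-ene and SnCl4 in CH2Cl2 at −78 °C. Aqueous work-up completes a Mukaiyama–Michael addition with in situ Nef hydrolysis, and C1 equilibrates to the trans isomer. This gives the 1,4-diketone directly and returns to the route at 9, bypassing 8 and step 5; no new compound is needed.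

Step 11 (acetylation of the hindered tertiary alcohol next to the C8 ester). Likely failure modes are slow reaction, 1,3-acyl scrambling or dehydration. The fallback installs the acetate before the propanoate and sets out from 18. TBSOTf and 2,6-lutidine at −78 °C silylate only the secondary hydroxyl and give 8-O-tert-butyldimethylsilyl torilolone F5. Ac2O with MgBr2·OEt2 and iPr2NEt acetylates the tertiary alcohol with no neighbouring acyl group present and gives the silyl ether acetate F6. HF·pyridine in THF removes the silyl group and gives 11-O-acetyl torilolone F7. Immediate propanoylation ((EtCO)2O, DMAP, 0 °C) returns to the route at 20.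

**Further compounds**

F1 | step 8 | (5R,8S,8aR)-5-(2-hydroxypropan-2-yl)-3,8-dimethyl-4,5,6,7,8,8a-hexahydroazulen-2(1H)-one | C1C[C@H](C)[C@H]2CC(=O)C(C)=C2C[C@@H]1C(C)(C)O
F2 | step 8 | diethylhydrosilyl ether of F1 | C1C[C@H](C)[C@H]2CC(=O)C(C)=C2C[C@@H]1C(C)(C)O[SiH](CC)CC
F3 | step 8 | trans-fused 2,2-diethyl-1,2-oxasilolane closed onto C8 (silicon α) | CC[Si]3(CC)[C@H]1C[C@H](C)[C@H]2CC(=O)C(C)=C2C[C@@H]1C(C)(C)O3
F4 | step 8 | 8-epi-torilolone, (5S,6S,8S,8aR)-6-hydroxy-5-(2-hydroxypropan-2-yl)-3,8-dimethyl-4,5,6,7,8,8a-hexahydroazulen-2(1H)-one | O[C@H]1C[C@H](C)[C@H]2CC(=O)C(C)=C2C[C@@H]1C(C)(C)O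
F0 | step 4 | none | none
F5 | step 11 | 8-O-tert-butyldimethylsilyl torilolone | CC(C)(C)[Si](C)(C)O[C@@H]1C[C@H](C)[C@H]2CC(=O)C(C)=C2C[C@@H]1C(C)(C)O
F6 | step 11 | 8-O-tert-butyldimethylsilyl 11-O-acetyl torilolone | CC(C)(C)[Si](C)(C)O[C@@H]1C[C@H](C)[C@H]2CC(=O)C(C)=C2C[C@@H]1C(C)(C)OC(C)=O
F7 | step 11 | 11-O-acetyl torilolone | O[C@@H]1C[C@H](C)[C@H]2CC(=O)C(C)=C2C[C@@H]1C(C)(C)OC(C)=O
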